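- I started from a leftover nobody had measured, the partner remaining in the alder run, and built from it one number to carry to the flasks asked about.

in all of them: starting material 20 mM
- alder: partner 1.5 equiv; protic impurity 1 mM; temperature 90 °C; run made earlier
- Friday's: partner 1.00 equiv; protic impurity 1.00 mM; temperature 90 °C; time 2.0 h
- Thursday's: partner 1.00 equiv; protic impurity 1.00 mM; temperature 60 °C; time 2.0 h
- Wednesday's: partner 1.00 equiv; protic impurity 1.00 mM; temperature 45 °C; time 2.0 h
- Sunday's: partner 1.00 equiv; protic impurity 1.00 mM; temperature 75 °C; time 2.0 h

alder run (percent of the starting material charged): time / min: target / % = 2.00: 33.8; 6.00: 23.1; 10.0: 21.0; 15.0: 19.6; 20.0: 19.8; 30.0: 20.2; 40.0: 19.1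

(each reading ± 0.5 percentage points)

* the best flask by amount of target, in percent of the starting material charged; "all alike" if 1.5 percentage points covers them all (Friday's / Thursday's / Wednesday's / Sunday's / all alike)
* amount of target at the end, in percent of the starting material charged, Friday's
* amount of target at the end, in percent of the starting material charged, Thursday's
* amount of target at the end, in percent of the starting material charged, Wednesday's
* amount of target at the end, in percent of the starting material charged, Sunday's

- the earlier runs do not show what temperature does; that part of a forecast is a guess

- With the main step by itself, starting material plus partner to target, the alder charge of 1.5 equiv partner allows target up to 100 %, but the first reading of 33.8 % already stood lower.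
- I then added the relaxation the alder curve shows: replacing its flat tail from 15.0 min on by its mean gave 19.7 %, and the excess over that mean shrank from 14 percentage points at 2.00 min to 3.4 points at 6.00 min.
- Running that same fall backwards to the start, as if the target had been made at once, gave 48.4 % made, of which the alder run kept a share of 40.7 %.
- I assumed that the rest of the processes, which held the made amount below 100 %, spent no partner, so I put the alder partner left over at 20.3 mM, and I replaced the falling c partner by its mean, 25.2 mM.
- I called the partner's pull the ratio of starting material made into target to starting material lost otherwise, divided by mean c partner, a selectivity factor, which came to 0.0372 mM⁻¹.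
- For Friday's, two rounds of that rule, each taking its mean partner from the round before, gave 36.1 % and then 37.9 % made, so with the alder kept share I reckoned 15.4 % target.
- Using the charged partner instead of its mean, in both flasks, put Friday's made amount at 38.4 %, which lay 0.50 points from the figure reckoned with the mean.
- The runs show nothing of temperature, so I guessed the same pull for Sunday's, Thursday's and Wednesday's, placed their target between 15.4 % and 37.9 % according to how far I guessed relaxation had gone in 2.0 h, and expected the coolest, Wednesday's, to come out best.
- The forecast also named Wednesday's, with 19 % for Friday's, above my figure, 21 % for Thursday's, 35 % for Wednesday's and 19.5 % for Sunday's, on the ground that “Much kinetic target should survive”.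
- The flasks gave 14.8 % on Friday's, 22.9 % on Thursday's, 32.1 % on Wednesday's and 18.3 % on Sunday's, so Wednesday's held the most target.

    starting material + protic impurity → quenched substrate (k = 52.0 M⁻¹ h⁻¹, Ea = 63.0 kJ mol⁻¹)
    starting material → side product A (k = 4.00 h⁻¹, Ea = 93.0 kJ mol⁻¹)
    2 starting material → side product B (k = 730 M⁻¹ h⁻¹, Ea = 64.0 kJ mol⁻¹)
    target ⇌ isomer of the product (K = 0.720, k = 0.610 h⁻¹, Ea = 96.0 kJ mol⁻¹, ΔH = 22.0 kJ mol⁻¹)
    starting material + partner → target (k = 590 M⁻¹ h⁻¹, Ea = 71.0 kJ mol⁻¹)
    (constants at 60 °C)

- Wednesday's target and isomer of the product together came to 38.1 %, which gives that flask a pull of 0.0380 mM⁻¹, beside the 0.0372 mM⁻¹ reckoned from the alder run, and a kept share of 84.2 %. On the neighbour, Wednesday's flask with 1.70 equiv of partner, that pull gave 53.4 % made in the first round and 52.1 % in the second, so 43.9 % target at the same kept share; that neighbour held 42.9 % target, with 70 % of its partner left over.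

The numbers in the tables were generated by integration with made-up constants, noise included.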